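(The readings come from a simulation from invented constants, noise included.)

3 questions stood on the violet flask: how it stands at 4.0 d, how much isomer of the product it holds then, and how much target a far longer wait leaves.

| setting | violet | grey | flask |
|---|---|---|---|
| starting material | 0.066 M | 0.033 M | 0.066 M |
| coupling partner | 0.099 M (fed, over 5.0 h) | 0.099 M (fed, over 5.0 h) | 0.0990 M (fed, over 5.0 h) |
| remark | the very flask that is asked about, followed so far | run made earlier |  |
| time |  |  | 4.0 d |

| run | time / h | isomer of the product / % | target / % | starting material / % |
|---|---|---|---|---|
| violet | 3.00 | 67.5 | 1.1 | 28.7 |
| violet | 10.0 | 98.0 | 1.7 | 0.8 |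
| violet | 20.0 | 97.3 | 0.5 | 3.0 |
| violet | 30.0 | 96.3 | 0.2 | 2.4 |
| violet | 40.0 | 97.5 | 0 | 1.8 |
| grey | 3.00 | 87.2 | 0 | 12.3 |
| grey | 10.0 | 98.7 | 1.8 | 1.4 |
| grey | 20.0 | 98.3 | 0.5 | 0.9 |
| grey | 30.0 | 101.0 | 0.5 | 0.6 |
| grey | 40.0 | 98.8 | 0 | 1.5 |

(scatter of a reading: 1 percentage point)

1. the state of affairs at 4.0 d: stopped, and by what, or still going (it is still moving / forward and back rates have come level / the coupling partner has run out first / all of the starting material has reacted)
2. amount of isomer of the product at 4.0 d, in percent of the starting material charged
3. amount of target if the flask were left three thousand times as long, in percent of the starting material charged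

- the reaction counts as stopped when no species that holds the starting material changes by six tenths of a point or more over the second half of the time

A step with rate constants both ways stops where forward rate equals back rate. Isomer over starting material then grows in step with free coupling partner: Q/A = κβ, where Q and A are shares of the starting material charged and β is the free share of the partner charge.

From 20.0 h on, the violet readings give Q/A = 40.4, a residue of 2.41%. If partner is consumed one for one, full conversion leaves β = 33.3%, and the small residue corrects this to 34.9%. Dividing gives 116 for κ, the hold number: Q/A per unit of free partner share, an equilibrium constant scaled by the partner charge.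

Grey, with half the starting material and the same partner charge, has a residue of 0.996% and gives 148. With a scatter of 1 percentage point on so small a residue, that is a weak reading, so I kept the violet value.

In violet, partner remained and the residue showed no drift beyond scatter, so I expected forward and back rates level at 4.0 d, with 97.6% isomer. The violet target readings fell to 0%, so I expected target to stay below 1 point.

The forecast said forward and back rates have come level, with 97.8% isomer where I had 97.6%, and 0.05% target, noting that “Nothing drifts from 20 to 40 h beyond noise”.

The flask gave forward and back rates have come level, with 97.0% isomer and 0.120% target.

    starting material + coupling partner ⇌ target (K = 4.70 M⁻¹, k = 2.52 M⁻¹ min⁻¹)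
    starting material + coupling partner ⇌ isomer of the product (K = 1100 M⁻¹, k = 1.00 M⁻¹ min⁻¹)
    coupling partner → decomposition product (k = 2.57 × 10⁻⁶ min⁻¹)

With 35% of the partner free, the hold number gives a residue of 2.44% on this flask, where 2.58% stands. The way back from isomer is the main reason for the missing isomer: the run without it reaches 100%, against 97.0%.

In a neighbour flask with 0.11 M of starting material, partner stands at 0.900 equiv, so residue and β must be solved together, and the same hold number gives a residue of 14.6%. The computed flask holds 15% starting material and 84.8% isomer.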